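# Proposed synthesis of CNP0308311.1: aryl ester to benzofuran by intramolecular Wittig closure

TBS = tert-butyldimethylsilyl throughout.

## The problem

The target 23 joins two oxygen heterocycles through one aryl–heteroaryl bond. C5 of a 2-aryl-3-hydroxymethyl-7-methoxy-2,3-dihydrobenzofuran is bonded to C2 of a 7-methoxybenzofuran that carries a 3-hydroxypropyl chain at C5. The only stereocentres are C2 (S) and C3 (R) of the dihydrofuran ring, and they are trans. While C3 carries an ester it can be epimerised and C2, which base cannot touch, dictates the trans arrangement. Once C3 carries CH2OH it is fixed, so the absolute configuration has to be set at C2 in one enantioselective event and relayed to C3. C2 is also the weak point: it is a benzylic aryl ether para to an oxygenated arene, so strong Lewis acid, forcing hydrogenolysis or a free phenoxide in hot base can open the ring through a quinone-methide-type ion. The free guaiacol-type phenol, the two primary alcohols and the electron-rich benzofuran call for an end game without oxidants or strong acid. The feature that opens the way is benzofuran C2: it is bonded to the ring oxygen O1 and to C5 of the dihydrobenzofuran and doubly bonded to C3, so it stands at the carboxyl oxidation level. It can therefore be the carbonyl carbon of an aryl ester of the dihydrobenzofuran-5-carboxylic acid, with benzofuran C3 as a benzylic carbon ortho to the ester oxygen, and the furan ring can be closed by an intramolecular carbonyl olefination after the halves have been joined by a simple acylation.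

## Retrosynthesis

**End game, 23 ⇐ 22 ⇐ 20.** No skeletal bond is cut. The phenol and the C3 hydroxymethyl group are traced to the bis-silyl ether 22, and the terminal hydroxyl of the chain to the allyl group of 20 by anti-Markovnikov hydration. Carrying an allyl group instead of a protected hydroxypropyl chain saves a protecting group and lets the benzofuran half start from an allylsalicylaldehyde. Two silyl ethers are preferred to benzyl ethers because one buffered fluoride step then ends the synthesis, with no hydrogenolysis in the presence of the benzofuran and the benzylic C2–O bond. The forward steps need a borane that takes a monosubstituted alkene and ignores the benzofuran C2=C3 bond.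

**Benzofuran ring, 20 ⇐ 18.** The C2=C3 double bond of the benzofuran is cut, giving the (2-acyloxybenzyl)phosphonium salt 18. The neighbouring cuts are the C5–C2′ bond between the rings (which needs a preformed 2-metallated benzofuran) and the O1–C2/C3–C3a pair (alkyne annulation, which needs an ethynyl dihydrobenzofuran). This cut is preferred because the ring closure and the union of the halves rest on an ester bond, and no transition metal meets the allyl group. The forward reaction must make the ylide attack its own ester carbonyl under a base too weak to disturb anything else.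

**Ester bond, 18 ⇐ 14 + 17.** The aryl ester C–O bond is cut to the bis-silylated acid 14 and the phosphonium phenol 17. Both are stable, separately purified fragments of about equal size, so the route is convergent. The coupling must be neutral enough to leave the silyl ethers and the phosphonium salt intact.

**Phosphonium phenol, 17 ⇐ 16 ⇐ 15.** The benzylic C–P bond is traced to the salicyl alcohol 16 and that to the aldehyde 15. The ortho hydroxyl assists ionisation of the benzylic alcohol, so PPh3·HBr installs the phosphonium group directly.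

**Carboxyl group and protecting-group exchange, 14 ⇐ 12 ⇐ 11 ⇐ 9.** The C5–CO2H bond is cut back to the aryl bromide 9 (bromine–lithium exchange, CO2). A bromide is the only carboxyl surrogate that passes through ester enolate, carbene and hydride chemistry unchanged. The phenol needs a benzyl ether upstream, because a silyl ether would not survive the methoxide of step 5 and a free phenoxide there would endanger C2. Benzyl cannot be hydrogenolysed while bromine is on the ring or after the allyl group has arrived. The exchange for silyl is therefore placed between 11 and 14, where one silylation covers phenol and primary alcohol together. The primary hydroxyl of 9 is carried as its lithium alkoxide through the carboxylation, which costs one equivalent of base and not a step.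

**Dihydrofuran ring and both stereocentres, 9 ⇐ 8 ⇐ 7 ⇐ 6.** After adjusting the C3 substituent to an ester (8), the C2–C3 bond is cut to the aryldiazoacetate 6. Carbene insertion into the benzylic ether C–H closes the ring and sets C2 under catalyst control. The kinetic cis ester 7 is turned into the trans ester 8 by enolate equilibration under the control of C2. Oxidative phenol coupling of ferulate-type monomers reaches the same skeleton faster but only as a racemate. An auxiliary-based aldol and cyclisation sequence would be longer. The precursor 6 is acyclic and achiral.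

**Diazo ester, 6 ⇐ 5 ⇐ 4 ⇐ 3 ⇐ 1 + 2.** Diazo transfer traces 6 to the arylacetate 5. The acetate carbon comes from a one-carbon homologation of aldehyde 3 through the enol ether 4. The benzylic ether C–O bond of 3 is cut to the benzyl alcohol 1 and the bromosalicylaldehyde 2. The ether is made first so that the phenol of 2 is never free during the homologation.

## Roads not taken

**Alternative 1:** Rhodium carbene C–H insertion as the strategic step. The cut is C2–C3 of the dihydrofuran. The diazo ester (6 of the present route) loses N2 on Rh2(R-PTTL)4, the carbene inserts into the benzylic ether C–H, and methoxide settles C3 trans, giving the bromo ester A1. A1 is identical with 8, so this road is already part of the chosen plan as the stereochemistry-setting step. The difference is the later union. Here the bromide would be used directly in a cross-coupling with a preformed 2-metallated benzofuran such as the boronate A2. That dispenses with the cryogenic carboxylation and the esterification, and is probably equal or slightly shorter in step count. Against it, A2 needs its own benzofuran synthesis and a C2 borylation, 2-benzofuranylboron reagents protodeboronate easily, and palladium would meet an allyl group and an unprotected or freshly protected C3 side chain. The chosen plan builds the benzofuran ring in the union step from a two-step phosphonium salt, without a precious metal, in a reaction established for 2-aryl-7-methoxybenzofurans.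

**Alternative 2:** Dötz benzannulation of the benzofuran benzene ring. The cut removes C3a–C4, C4–C5 and C6–C7. The furyl(methoxy)carbene pentacarbonylchromium complex A4 (zerovalent chromium) is heated with the silylated pentynol A5. Alkyne and CO insertion followed by electrocyclisation onto furan C3 gives the 4-hydroxy-7-methoxybenzofuran A3. Its merits are real: the methoxy group and the chain are placed with predictable regiochemistry, and the chain arrives at its final oxidation level, so no hydroboration is needed. For this target, however, A3 carries a C4 hydroxyl that the natural product lacks, which costs a sulfonylation and a reduction. Chromium is used stoichiometrically. A4 would have to be assembled on the fully elaborated, enantiopure dihydrobenzofuran by furan metalation, addition to Cr(CO)6 and O-methylation. The chosen plan is shorter, needs no deoxygenation, and exposes the valuable half only to an esterification and an amine base.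

**Alternative 3:** Palladium/norbornene annulation of an aryl iodide with a cis-epoxide. The cut is C3–C3a and O1–C7a. With Pd(OAc)2, XPhos, a carboxy-substituted norbornene and K2CO3, the aryl iodide A7 is alkylated at its free ortho carbon by the epoxide A8 with inversion, and the liberated alkoxide closes the C–O bond at the former iodide carbon. The cis-epoxide thus becomes the trans tris-pivalate A6, one ester cleavage from the target. On paper this is the most convergent and shortest road, and it would derive both stereocentres stereospecifically from one epoxide; in that respect it is better than the chosen plan. Its weak points are mechanistic. The annulation is established for monosubstituted epoxides, while A8 is an internal, benzylic epoxide. The palladacycle would have to attack the carbon bearing CH2OPiv although the benzylic carbon is electronically preferred, and aryl epoxides rearrange readily to carbonyl compounds under Lewis-acidic palladium. A8 also needs an asymmetric epoxidation of a (Z)-cinnamyl ester, and A7 still needs a benzofuran synthesis. The chosen plan is longer but every step has been shown on its substrate class.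

Key step: step 13

Assumption on the sense of induction: Rh2(R-PTTL)4 is taken to select the hydrogen leading to the 2S configuration, by analogy with the cis-2-aryl-2,3-dihydrobenzofuran-3-carboxylates made with this catalyst family; if the sense is opposite for 6, Rh2(S-PTTL)4 is used and nothing else changes.

Assumption on starting materials: 1, 2 and 15 are taken as catalogue compounds; 1 is otherwise two routine steps from vanillin (benzylation, NaBH4) and 15 one ortho-formylation from eugenol.

## Route

Step 1
Reactants: 1 4-(benzyloxy)-3-methoxybenzyl alcohol; 2 5-bromo-2-hydroxy-3-methoxybenzaldehyde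
Product: 3 2-{[4-(benzyloxy)-3-methoxybenzyl]oxy}-5-bromo-3-methoxybenzaldehyde
Conditions: PPh3, DIAD, THF, 0 °C to rt
Reagents that add atoms: none
Why: Mitsunobu etherification; the phenol of 2 is acidic (ortho formyl, para bromo) and the electron-rich primary benzylic oxyphosphonium ion is displaced readily, under neutral conditions that leave the aldehyde and the aryl bromide alone.

Step 2
Reactants: 3 2-{[4-(benzyloxy)-3-methoxybenzyl]oxy}-5-bromo-3-methoxybenzaldehyde
Product: 4 1-{[4-(benzyloxy)-3-methoxybenzyl]oxy}-4-bromo-2-methoxy-6-(2-methoxyethenyl)benzene (E/Z mixture)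
Conditions: MeOCH2PPh3Cl, KOtBu, THF, 0 °C to rt
Reagents that add atoms: (methoxymethyl)triphenylphosphonium chloride, COC[P+](c1ccccc1)(c1ccccc1)c1ccccc1.[Cl-]
Why: Wittig olefination with the non-stabilised methoxymethylene ylide; the E/Z mixture is used as such because both isomers converge in step 3.

Step 3
Reactants: 4 1-{[4-(benzyloxy)-3-methoxybenzyl]oxy}-4-bromo-2-methoxy-6-(2-methoxyethenyl)benzene
Product: 5 methyl 2-(2-{[4-(benzyloxy)-3-methoxybenzyl]oxy}-5-bromo-3-methoxyphenyl)acetate
Conditions: pyridinium chlorochromate (C5H5NH)[CrO3Cl], NaOAc, CH2Cl2, rt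
Reagents that add atoms: pyridinium chlorochromate, [O-][Cr](=O)(=O)Cl.c1cc[nH+]cc1
Why: Chromate oxidation of an enol ether to the ester: hexavalent chromium adds across the electron-rich double bond and a 1,2-hydride shift places the carbonyl on the oxygen-bearing carbon, so the one-carbon homologation is completed without passing through the arylacetaldehyde; NaOAc buffers the reagent to protect the acid-sensitive benzylic aryl ether.

Step 4
Reactants: 5 methyl 2-(2-{[4-(benzyloxy)-3-methoxybenzyl]oxy}-5-bromo-3-methoxyphenyl)acetate
Product: 6 methyl 2-(2-{[4-(benzyloxy)-3-methoxybenzyl]oxy}-5-bromo-3-methoxyphenyl)-2-diazoacetate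
Conditions: 4-acetamidobenzenesulfonyl azide, DBU, MeCN, 0 °C to rt
Reagents that add atoms: 4-acetamidobenzenesulfonyl azide, CC(=O)Nc1ccc(cc1)S(=O)(=O)N=[N+]=[N-]
Why: Regitz diazo transfer; DBU forms the benzylic ester enolate, which attacks the terminal azide nitrogen, and fragmentation gives the donor/acceptor diazo ester and the sulfonamide.

Step 5
Reactants: 6 methyl 2-(2-{[4-(benzyloxy)-3-methoxybenzyl]oxy}-5-bromo-3-methoxyphenyl)-2-diazoacetate
Product: 8 methyl (2S,3S)-2-[4-(benzyloxy)-3-methoxyphenyl]-5-bromo-7-methoxy-2,3-dihydro-1-benzofuran-3-carboxylate (trans ester), via cis ester 7 (not isolated)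
Conditions: Rh2(R-PTTL)4 (dirhodium tetrakis[N-phthaloyl-(R)-tert-leucinate], 1 mol%), toluene, −60 °C; then NaOMe, MeOH, 0 °C to rt
Reagents that add atoms: none
Why: Enantioselective intramolecular carbene C–H insertion: the divalent rhodium carbene inserts into one of the two enantiotopic hydrogens of the OCH2Ar group (activated by the ether oxygen and the electron-rich arene) in a five-membered closure, and the chiral carboxylate pocket chooses the hydrogen, which sets C2 as S and gives the kinetic cis ester 7. Methoxide then equilibrates C3 through the ester enolate to the more stable trans ester 8; C2 has no acidic hydrogen and so controls C3.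

Step 6
Reactants: 8 methyl (2S,3S)-2-[4-(benzyloxy)-3-methoxyphenyl]-5-bromo-7-methoxy-2,3-dihydro-1-benzofuran-3-carboxylate
Product: 9 [(2S,3R)-2-[4-(benzyloxy)-3-methoxyphenyl]-5-bromo-7-methoxy-2,3-dihydro-1-benzofuran-3-yl]methanol
Conditions: LiBH4, THF, 0 °C to rt
Reagents that add atoms: none
Why: Chemoselective borohydride reduction of the ester to the primary alcohol; aryl bromide and benzyl ether are untouched, and C3 is no longer epimerisable afterwards (the descriptor changes from S to R only because the substituent priorities change).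

Step 7
Reactants: 9 [(2S,3R)-2-[4-(benzyloxy)-3-methoxyphenyl]-5-bromo-7-methoxy-2,3-dihydro-1-benzofuran-3-yl]methanol
Product: 11 (2S,3R)-2-[4-(benzyloxy)-3-methoxyphenyl]-3-(hydroxymethyl)-7-methoxy-2,3-dihydro-1-benzofuran-5-carboxylic acid, via dilithio alkoxide aryllithium 10 (not isolated)
Conditions: t-BuLi (3.2 equiv), THF, −78 °C; CO2 (gas), −78 °C to rt; aq. HCl to pH 3
Reagents that add atoms: carbon dioxide, O=C=O; tert-butyllithium, [Li]C(C)(C)C (lithium in intermediate 10 only)
Why: Bromine–lithium exchange and carboxylation; the first equivalent of t-BuLi deprotonates the alcohol, the next two effect the exchange and destroy the tert-butyl bromide, and the aryllithium, flanked only by hydrogens, is trapped by CO2. The acid is purified by acid–base extraction.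

Step 8
Reactants: 11 (2S,3R)-2-[4-(benzyloxy)-3-methoxyphenyl]-3-(hydroxymethyl)-7-methoxy-2,3-dihydro-1-benzofuran-5-carboxylic acid
Product: 12 (2S,3R)-2-(4-hydroxy-3-methoxyphenyl)-3-(hydroxymethyl)-7-methoxy-2,3-dihydro-1-benzofuran-5-carboxylic acid
Conditions: H2 (1 atm), Pd/C (10%), EtOAc–MeOH, rt
Reagents that add atoms: none
Why: Hydrogenolysis of the primary aryl benzyl ether, which is much faster than cleavage of the hindered cyclic C2–O bond; bromine is already gone and no alkene is present yet.

Step 9
Reactants: 12 (2S,3R)-2-(4-hydroxy-3-methoxyphenyl)-3-(hydroxymethyl)-7-methoxy-2,3-dihydro-1-benzofuran-5-carboxylic acid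
Product: 14 (2S,3R)-2-{4-[(TBS)oxy]-3-methoxyphenyl}-3-{[(TBS)oxy]methyl}-7-methoxy-2,3-dihydro-1-benzofuran-5-carboxylic acid, via tris-silyl silyl ester 13 (not isolated)
Conditions: TBSCl (3.5 equiv), imidazole, DMF, rt; then AcOH, THF–H2O, rt
Reagents that add atoms: tert-butyldimethylsilyl chloride, CC(C)(C)[Si](C)(C)Cl
Why: Imidazole-mediated silylation of phenol, primary alcohol and acid; the silyl ester is far more labile than the two silyl ethers and is hydrolysed selectively by brief aqueous acetic acid.

Step 10
Reactants: 15 5-allyl-2-hydroxy-3-methoxybenzaldehyde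
Product: 16 4-allyl-2-(hydroxymethyl)-6-methoxyphenol
Conditions: NaBH4, MeOH, 0 °C
Reagents that add atoms: none
Why: Borohydride reduction of the aldehyde to the salicyl alcohol; the allyl group is inert.

Step 11
Reactants: 16 4-allyl-2-(hydroxymethyl)-6-methoxyphenol
Product: 17 (5-allyl-2-hydroxy-3-methoxybenzyl)triphenylphosphonium bromide
Conditions: PPh3·HBr, MeCN, reflux
Reagents that add atoms: triphenylphosphine hydrobromide, [Br-].c1ccc(cc1)[PH+](c1ccccc1)c1ccccc1
Why: Acid-promoted substitution of an ortho-hydroxybenzylic alcohol by PPh3 through the o-quinone methide or benzylic cation, the standard preparation of (2-hydroxybenzyl)phosphonium salts; the salt crystallises, and the isolated alkene does not add HBr from the phosphine salt.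

Step 12
Reactants: 14 (2S,3R)-2-{4-[(TBS)oxy]-3-methoxyphenyl}-3-{[(TBS)oxy]methyl}-7-methoxy-2,3-dihydro-1-benzofuran-5-carboxylic acid; 17 (5-allyl-2-hydroxy-3-methoxybenzyl)triphenylphosphonium bromide
Product: 18 {5-allyl-2-[({(2S,3R)-2-{4-[(TBS)oxy]-3-methoxyphenyl}-3-{[(TBS)oxy]methyl}-7-methoxy-2,3-dihydro-1-benzofuran-5-yl}carbonyl)oxy]-3-methoxybenzyl}triphenylphosphonium bromide
Conditions: DCC, DMAP (0.1 equiv), CH2Cl2, 0 °C to rt; filter, precipitate with Et2O
Reagents that add atoms: none
Why: Steglich esterification; the phenol of 17 is acidified by the neighbouring phosphonium group and acylates as its phenolate on the acylpyridinium ion, and the neutral conditions keep both silyl ethers and give no ylide at room temperature.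

Step 13
Reactants: 18 {5-allyl-2-[({(2S,3R)-2-{4-[(TBS)oxy]-3-methoxyphenyl}-3-{[(TBS)oxy]methyl}-7-methoxy-2,3-dihydro-1-benzofuran-5-yl}carbonyl)oxy]-3-methoxybenzyl}triphenylphosphonium bromide
Product: 20 (2S,3R)-5-(5-allyl-7-methoxy-1-benzofuran-2-yl)-2-{4-[(TBS)oxy]-3-methoxyphenyl}-3-{[(TBS)oxy]methyl}-7-methoxy-2,3-dihydro-1-benzofuran, via phosphonium ylide 19 (not isolated)
Conditions: Et3N (3 equiv), toluene (0.01 M), reflux
Reagents that add atoms: none
Why: Et3N deprotonates the benzylic phosphonium salt to the semi-stabilised ylide 19, which is present only in low stationary concentration. The ylide carbon adds to the carbonyl carbon of the adjacent aryl ester in a 5-exo-trig closure to an oxaphosphetane fused to the new five-membered ring, and loss of Ph3PO leaves the C2=C3 double bond of the furan. The closest known reaction type is the intramolecular Wittig olefination of (2-acyloxybenzyl)triphenylphosphonium salts to 2-substituted benzofurans, which is established for 2-aryl-7-methoxybenzofurans. Ester carbonyls are poor Wittig acceptors in general, but here the attack passes through a five-membered transition state and the collapse is driven by the aromatic furan and the P=O bond. No stereocentre is formed, and C2 and C3 of the dihydrobenzofuran are out of reach of an amine base because C3 now carries CH2OTBS. The selectivity needed is attack of the ylide on its own ester and not on that of a second molecule, which would give a 3-acylbenzofuran and a deacylated phenol; it is secured by high dilution, the absence of any free acylating agent (the ester was isolated in step 12) and the five-membered transition state. The silyl ethers survive, and the allyl group is not isomerised by Et3N.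

Step 14
Reactants: 20 (2S,3R)-5-(5-allyl-7-methoxy-1-benzofuran-2-yl)-2-{4-[(TBS)oxy]-3-methoxyphenyl}-3-{[(TBS)oxy]methyl}-7-methoxy-2,3-dihydro-1-benzofuran
Product: 22 3-{2-[(2S,3R)-2-{4-[(TBS)oxy]-3-methoxyphenyl}-3-{[(TBS)oxy]methyl}-7-methoxy-2,3-dihydro-1-benzofuran-5-yl]-7-methoxy-1-benzofuran-5-yl}propan-1-ol, via B-alkyl-9-BBN borane 21 (not isolated)
Conditions: 9-BBN, THF, 0 °C to rt; then aq. NaOAc, H2O2 (30%), 0 °C to rt
Reagents that add atoms: 9-borabicyclo[3.3.1]nonane (9-BBN), B1C2CCCC1CCC2 (boron and the bicyclic carbons, in intermediate 21 only); hydrogen peroxide, OO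
Why: Hydroboration–oxidation; the bulky borane adds to the monosubstituted alkene with anti-Markovnikov regiochemistry and does not touch the aromatic benzofuran C2=C3 bond, and the near-neutral acetate-buffered oxidation spares the aryl silyl ether.

Step 15
Reactants: 22 3-{2-[(2S,3R)-2-{4-[(TBS)oxy]-3-methoxyphenyl}-3-{[(TBS)oxy]methyl}-7-methoxy-2,3-dihydro-1-benzofuran-5-yl]-7-methoxy-1-benzofuran-5-yl}propan-1-ol
Product: 23 4-[(2S,3R)-3-(hydroxymethyl)-5-[5-(3-hydroxypropyl)-7-methoxy-1-benzofuran-2-yl]-7-methoxy-2,3-dihydro-1-benzofuran-2-yl]-2-methoxyphenol (CNP0308311.1)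
Conditions: Bu4NF (3 equiv), AcOH (3 equiv), THF, 0 °C to rt
Reagents that add atoms: none
Why: Fluoride-mediated desilylation of the aryl and the primary alkyl silyl ether in one operation; acetic acid buffers the liberated phenoxide, so the benzylic C2–O bond is never exposed to a basic phenoxide.

## Compound list

1 | 4-(benzyloxy)-3-methoxybenzyl alcohol | COc1cc(CO)ccc1OCc1ccccc1 | starting material
2 | 5-bromo-2-hydroxy-3-methoxybenzaldehyde | COc1cc(Br)cc(C=O)c1O | starting material
3 | 2-{[4-(benzyloxy)-3-methoxybenzyl]oxy}-5-bromo-3-methoxybenzaldehyde | COc1cc(COc2c(OC)cc(Br)cc2C=O)ccc1OCc1ccccc1 | intermediate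
4 | 1-{[4-(benzyloxy)-3-methoxybenzyl]oxy}-4-bromo-2-methoxy-6-(2-methoxyethenyl)benzene (E/Z mixture) | COC=Cc1cc(Br)cc(OC)c1OCc1ccc(OCc2ccccc2)c(OC)c1 | intermediate
5 | methyl 2-(2-{[4-(benzyloxy)-3-methoxybenzyl]oxy}-5-bromo-3-methoxyphenyl)acetate | COC(=O)Cc1cc(Br)cc(OC)c1OCc1ccc(OCc2ccccc2)c(OC)c1 | intermediate
6 | methyl 2-(2-{[4-(benzyloxy)-3-methoxybenzyl]oxy}-5-bromo-3-methoxyphenyl)-2-diazoacetate | COC(=O)C(=[N+]=[N-])c1cc(Br)cc(OC)c1OCc1ccc(OCc2ccccc2)c(OC)c1 | intermediate
7 | methyl (2S,3R)-2-[4-(benzyloxy)-3-methoxyphenyl]-5-bromo-7-methoxy-2,3-dihydro-1-benzofuran-3-carboxylate (cis; not isolated) | COc1cc([C@H]2Oc3c(OC)cc(Br)cc3[C@H]2C(=O)OC)ccc1OCc1ccccc1 | intermediate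
8 | methyl (2S,3S)-2-[4-(benzyloxy)-3-methoxyphenyl]-5-bromo-7-methoxy-2,3-dihydro-1-benzofuran-3-carboxylate (trans) | COc1cc([C@H]2Oc3c(OC)cc(Br)cc3[C@@H]2C(=O)OC)ccc1OCc1ccccc1 | intermediate
9 | [(2S,3R)-2-[4-(benzyloxy)-3-methoxyphenyl]-5-bromo-7-methoxy-2,3-dihydro-1-benzofuran-3-yl]methanol (trans) | COc1cc([C@H]2Oc3c(OC)cc(Br)cc3[C@@H]2CO)ccc1OCc1ccccc1 | intermediate
10 | lithium [(2S,3R)-2-[4-(benzyloxy)-3-methoxyphenyl]-5-lithio-7-methoxy-2,3-dihydro-1-benzofuran-3-yl]methanolate (not isolated) | COc1cc([C@H]2Oc3c(OC)cc([Li])cc3[C@@H]2CO[Li])ccc1OCc1ccccc1 | intermediate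
11 | (2S,3R)-2-[4-(benzyloxy)-3-methoxyphenyl]-3-(hydroxymethyl)-7-methoxy-2,3-dihydro-1-benzofuran-5-carboxylic acid | COc1cc([C@H]2Oc3c(OC)cc(C(=O)O)cc3[C@@H]2CO)ccc1OCc1ccccc1 | intermediate
12 | (2S,3R)-2-(4-hydroxy-3-methoxyphenyl)-3-(hydroxymethyl)-7-methoxy-2,3-dihydro-1-benzofuran-5-carboxylic acid | COc1cc([C@H]2Oc3c(OC)cc(C(=O)O)cc3[C@@H]2CO)ccc1O | intermediate
13 | tert-butyldimethylsilyl (2S,3R)-2-{4-[(TBS)oxy]-3-methoxyphenyl}-3-{[(TBS)oxy]methyl}-7-methoxy-2,3-dihydro-1-benzofuran-5-carboxylate (not isolated) | COc1cc([C@H]2Oc3c(OC)cc(C(=O)O[Si](C)(C)C(C)(C)C)cc3[C@@H]2CO[Si](C)(C)C(C)(C)C)ccc1O[Si](C)(C)C(C)(C)C | intermediate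
14 | (2S,3R)-2-{4-[(TBS)oxy]-3-methoxyphenyl}-3-{[(TBS)oxy]methyl}-7-methoxy-2,3-dihydro-1-benzofuran-5-carboxylic acid | COc1cc([C@H]2Oc3c(OC)cc(C(=O)O)cc3[C@@H]2CO[Si](C)(C)C(C)(C)C)ccc1O[Si](C)(C)C(C)(C)C | intermediate
15 | 5-allyl-2-hydroxy-3-methoxybenzaldehyde | C=CCc1cc(OC)c(O)c(C=O)c1 | starting material
16 | 4-allyl-2-(hydroxymethyl)-6-methoxyphenol | C=CCc1cc(OC)c(O)c(CO)c1 | intermediate
17 | (5-allyl-2-hydroxy-3-methoxybenzyl)triphenylphosphonium bromide | C=CCc1cc(OC)c(O)c(C[P+](c2ccccc2)(c2ccccc2)c2ccccc2)c1.[Br-] | intermediate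
18 | {5-allyl-2-[({(2S,3R)-2-{4-[(TBS)oxy]-3-methoxyphenyl}-3-{[(TBS)oxy]methyl}-7-methoxy-2,3-dihydro-1-benzofuran-5-yl}carbonyl)oxy]-3-methoxybenzyl}triphenylphosphonium bromide | COc1cc([C@H]2Oc3c(OC)cc(C(=O)Oc4c(OC)cc(CC=C)cc4C[P+](c5ccccc5)(c6ccccc6)c7ccccc7)cc3[C@@H]2CO[Si](C)(C)C(C)(C)C)ccc1O[Si](C)(C)C(C)(C)C.[Br-] | intermediate
19 | ylide of 18: 5-allyl-3-methoxy-2-(aroyloxy)benzylidene-triphenylphosphorane, aroyl being the (2S,3R)-acyl group of 14 (not isolated) | COc1cc([C@H]2Oc3c(OC)cc(C(=O)Oc4c(OC)cc(CC=C)cc4C=P(c5ccccc5)(c6ccccc6)c7ccccc7)cc3[C@@H]2CO[Si](C)(C)C(C)(C)C)ccc1O[Si](C)(C)C(C)(C)C | intermediate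
20 | (2S,3R)-5-(5-allyl-7-methoxy-1-benzofuran-2-yl)-2-{4-[(TBS)oxy]-3-methoxyphenyl}-3-{[(TBS)oxy]methyl}-7-methoxy-2,3-dihydro-1-benzofuran | COc1cc([C@H]2Oc3c(OC)cc(-c4cc5cc(CC=C)cc(OC)c5o4)cc3[C@@H]2CO[Si](C)(C)C(C)(C)C)ccc1O[Si](C)(C)C(C)(C)C | intermediate
21 | B-alkyl-9-BBN adduct of 20: 9-{3-[2-(dihydrobenzofuran-5-yl)-7-methoxy-1-benzofuran-5-yl]propyl}-9-borabicyclo[3.3.1]nonane, (2S,3R), bis-TBS (not isolated) | COc1cc([C@H]2Oc3c(OC)cc(-c4cc5cc(CCCB6C7CCCC6CCC7)cc(OC)c5o4)cc3[C@@H]2CO[Si](C)(C)C(C)(C)C)ccc1O[Si](C)(C)C(C)(C)C | intermediate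
22 | 3-{2-[(2S,3R)-2-{4-[(TBS)oxy]-3-methoxyphenyl}-3-{[(TBS)oxy]methyl}-7-methoxy-2,3-dihydro-1-benzofuran-5-yl]-7-methoxy-1-benzofuran-5-yl}propan-1-ol | COc1cc([C@H]2Oc3c(OC)cc(-c4cc5cc(CCCO)cc(OC)c5o4)cc3[C@@H]2CO[Si](C)(C)C(C)(C)C)ccc1O[Si](C)(C)C(C)(C)C | intermediate
23 | 4-[(2S,3R)-3-(hydroxymethyl)-5-[5-(3-hydroxypropyl)-7-methoxy-1-benzofuran-2-yl]-7-methoxy-2,3-dihydro-1-benzofuran-2-yl]-2-methoxyphenol (CNP0308311.1) | COc1cc([C@H]2Oc3c(OC)cc(-c4cc5cc(CCCO)cc(OC)c5o4)cc3[C@@H]2CO)ccc1O | target

## Step count and risks

Total: 15 steps. Longest linear sequence: 13 steps (steps 1–9 and 12–15, from 1 and 2 to 23); the branch from 15 adds steps 10 and 11.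

**Step 13 (key step).** The most likely failure is intermolecular acyl transfer: the ylide of one molecule is acylated by the ester of another, leading to 3-acylated benzofuran and deacylated phenol. This is favoured when the sparingly soluble salt reacts at high local concentration. Ester cleavage by adventitious water is the second risk. The fallback sets out from 14 and 15 and returns at 20. Steglich esterification of 14 with the phenol of aldehyde 15 (DCC, DMAP, CH2Cl2) would give the 4-allyl-2-formyl-6-methoxyphenyl ester F1. Low-valent titanium (TiCl3, Zn dust, DME, reflux) would then couple the aldehyde and ester carbonyls reductively in an intramolecular McMurry-type oxo-ester coupling, a known benzofuran synthesis that forms the same C2=C3 bond without any ylide.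

**Step 3.** The chromium reagent may cleave the enol ether double bond oxidatively instead of transferring one oxygen, or its acidity may solvolyse the electron-rich benzylic aryl ether. The fallback sets out from 4 and returns at 5. Dilute aqueous HCl in THF would hydrolyse the enol ether to the arylacetaldehyde F2. Pinnick oxidation (NaClO2, NaH2PO4, 2-methyl-2-butene, t-BuOH–H2O) would give the arylacetic acid F3. Methylation (MeI, K2CO3, DMF) would give 5.

**Step 5.** Discrimination between the two enantiotopic benzylic hydrogens may be insufficient, or of the opposite sense, because the methoxy group ortho to the ether oxygen twists the OCH2Ar arm away from the geometry of the simpler precedents. Enantiomeric purity may also erode during the methoxide equilibration through reversible retro-oxa-Michael opening of the ester enolate. The fallback sets out from 5 and returns at 9, and it makes the stereochemical outcome separable by chromatography or crystallisation: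
- Saponification (LiOH, THF–H2O) gives the acid F3.
- Esterification with (S)-2-hydroxy-1-(pyrrolidin-1-yl)propan-1-one (EDC, DMAP) gives the lactamide ester F4.
- Diazo transfer (4-acetamidobenzenesulfonyl azide, DBU) gives the diazo ester F5.
- Insertion with Rh2(DOSP)4 (dirhodium tetrakis[N-(4-dodecylbenzenesulfonyl)prolinate], enantiomer chosen for the 2S,3S ring configuration) in CH2Cl2, a known auxiliary-assisted version of the same C–H insertion, should give the trans ester F6 as a diastereomer that can be purified.
- LiBH4 removes the auxiliary reductively and gives 9.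
- If the mismatched pair results, the (R)-lactamide is taken.

**Step 7.** The aryllithium may be quenched (net protodebromination), or the exchange may stay incomplete, because the lithium alkoxide–aryllithium aggregate is poorly soluble at −78 °C. The fallback sets out from 9 and returns at 11. Palladium-catalysed methoxycarbonylation (Pd(OAc)2, Xantphos, CO at 1 atm, MeOH, Et3N, 70 °C) would convert the bromide into the methyl ester F7. Saponification (LiOH, THF–MeOH–H2O) would give 11. No organolithium is involved, and the free primary alcohol is tolerated.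

## Further compounds

F1 | step 13 | 4-allyl-2-formyl-6-methoxyphenyl (2S,3R)-2-{4-[(TBS)oxy]-3-methoxyphenyl}-3-{[(TBS)oxy]methyl}-7-methoxy-2,3-dihydro-1-benzofuran-5-carboxylate | COc1cc([C@H]2Oc3c(OC)cc(C(=O)Oc4c(OC)cc(CC=C)cc4C=O)cc3[C@@H]2CO[Si](C)(C)C(C)(C)C)ccc1O[Si](C)(C)C(C)(C)C
F2 | step 3 | 2-(2-{[4-(benzyloxy)-3-methoxybenzyl]oxy}-5-bromo-3-methoxyphenyl)acetaldehyde | O=CCc1cc(Br)cc(OC)c1OCc1ccc(OCc2ccccc2)c(OC)c1
F3 | step 3 | 2-(2-{[4-(benzyloxy)-3-methoxybenzyl]oxy}-5-bromo-3-methoxyphenyl)acetic acid | OC(=O)Cc1cc(Br)cc(OC)c1OCc1ccc(OCc2ccccc2)c(OC)c1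
F4 | step 5 | (2S)-1-oxo-1-(pyrrolidin-1-yl)propan-2-yl 2-(2-{[4-(benzyloxy)-3-methoxybenzyl]oxy}-5-bromo-3-methoxyphenyl)acetate | C[C@H](OC(=O)Cc1cc(Br)cc(OC)c1OCc1ccc(OCc2ccccc2)c(OC)c1)C(=O)N1CCCC1
F5 | step 5 | (2S)-1-oxo-1-(pyrrolidin-1-yl)propan-2-yl 2-(2-{[4-(benzyloxy)-3-methoxybenzyl]oxy}-5-bromo-3-methoxyphenyl)-2-diazoacetate | C[C@H](OC(=O)C(=[N+]=[N-])c1cc(Br)cc(OC)c1OCc1ccc(OCc2ccccc2)c(OC)c1)C(=O)N1CCCC1
F6 | step 5 | (2S)-1-oxo-1-(pyrrolidin-1-yl)propan-2-yl (2S,3S)-2-[4-(benzyloxy)-3-methoxyphenyl]-5-bromo-7-methoxy-2,3-dihydro-1-benzofuran-3-carboxylate (trans) | COc1cc([C@H]2Oc3c(OC)cc(Br)cc3[C@@H]2C(=O)O[C@@H](C)C(=O)N4CCCC4)ccc1OCc1ccccc1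
F7 | step 7 | methyl (2S,3R)-2-[4-(benzyloxy)-3-methoxyphenyl]-3-(hydroxymethyl)-7-methoxy-2,3-dihydro-1-benzofuran-5-carboxylate | COc1cc([C@H]2Oc3c(OC)cc(C(=O)OC)cc3[C@@H]2CO)ccc1OCc1ccccc1
A1 | alternative 1 | methyl (2S,3S)-2-[4-(benzyloxy)-3-methoxyphenyl]-5-bromo-7-methoxy-2,3-dihydro-1-benzofuran-3-carboxylate (trans; identical with 8) | COc1cc([C@H]2Oc3c(OC)cc(Br)cc3[C@@H]2C(=O)OC)ccc1OCc1ccccc1
A2 | alternative 1 | 2-(5-allyl-7-methoxy-1-benzofuran-2-yl)-4,4,5,5-tetramethyl-1,3,2-dioxaborolane | C=CCc1cc(OC)c2oc(cc2c1)B1OC(C)(C)C(C)(C)O1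
A3 | alternative 2 | 2-[(2S,3R)-2-{4-[(TBS)oxy]-3-methoxyphenyl}-3-{[(TBS)oxy]methyl}-7-methoxy-2,3-dihydro-1-benzofuran-5-yl]-7-methoxy-5-{3-[(TBS)oxy]propyl}-1-benzofuran-4-ol | COc1cc([C@H]2Oc3c(OC)cc(-c4cc5c(O)c(CCCO[Si](C)(C)C(C)(C)C)cc(OC)c5o4)cc3[C@@H]2CO[Si](C)(C)C(C)(C)C)ccc1O[Si](C)(C)C(C)(C)C
A4 | alternative 2 | pentacarbonyl{methoxy[5-((2S,3R)-2-{4-[(TBS)oxy]-3-methoxyphenyl}-3-{[(TBS)oxy]methyl}-7-methoxy-2,3-dihydro-1-benzofuran-5-yl)furan-2-yl]methylidene}chromium | COc1cc([C@H]2Oc3c(OC)cc(-c4ccc(o4)C(OC)=[Cr](=C=O)(=C=O)(=C=O)(=C=O)=C=O)cc3[C@@H]2CO[Si](C)(C)C(C)(C)C)ccc1O[Si](C)(C)C(C)(C)C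
A5 | alternative 2 | tert-butyldimethyl(pent-4-yn-1-yloxy)silane | C#CCCCO[Si](C)(C)C(C)(C)C
A6 | alternative 3 | tris-pivalate of the target, (2S,3R)-trans | COc1cc([C@H]2Oc3c(OC)cc(-c4cc5cc(CCCOC(=O)C(C)(C)C)cc(OC)c5o4)cc3[C@@H]2COC(=O)C(C)(C)C)ccc1OC(=O)C(C)(C)C
A7 | alternative 3 | 3-[2-(4-iodo-3-methoxyphenyl)-7-methoxy-1-benzofuran-5-yl]propyl 2,2-dimethylpropanoate | COc1cc(-c2cc3cc(CCCOC(=O)C(C)(C)C)cc(OC)c3o2)ccc1I
A8 | alternative 3 | [(2S,3R)-3-{4-[(2,2-dimethylpropanoyl)oxy]-3-methoxyphenyl}oxiran-2-yl]methyl 2,2-dimethylpropanoate (cis-epoxide) | CC(C)(C)C(=O)OC[C@@H]1O[C@@H]1c1ccc(OC(=O)C(C)(C)C)c(OC)c1
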